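**Plan**

1. Retrosynthetic cuts, in order: the C7 benzyl ester and the C3 carbonyl (last adjustments); C3–C4 (aldol, ring A); C4–C5 (Michael addition of a propanoate carried on O10, lactone ring); C1–C10 (organocerium); then C11–C12 (carbonyl-ene, ring C) and C13–C16 (aldol, ring D); finally C9=C11 and C6=C7 (double Wittig) and the two alkylations at C8, back to cyclopentane-1,3-dione.
2. Enabling feature: in ring B the quaternary C8 lies between C9 and C6, each of which carries exactly one exocyclic carbon (C11 and C7) and which are tied by C10–C5. Ring B is thus a masked mirror-symmetric 2,2-disubstituted 1,3-dimethylidenecyclopentane, and a C12 aldehyde held on C13 of ring D can reach only the methylidene on its own face.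
3. Forward order of rings: ring B (bought) → ring D (spiro, aldol) → ring C (ene; the bicyclo[3.2.1]octane is complete and C8 becomes stereogenic) → oxidation pattern of ring B → lactone ring → ring A.
4. Stereochemistry: C13 and C16 from (R)-proline; C8 from group selection in the ene step; C9 by equilibration next to the C10 ketone; C10 by addition anti to C11; C5 by the O10 tether; C6 by equilibration trans to C4; C4 by the bridged ring; C3 by K[(s-Bu)3BH].

Key step: step 7

Remark: locants are gibberellane locants (C7 = carboxyl carbon on C6, C18 = methyl on C4, C19 = lactone carbonyl, C17 = methyl on C16), α is the face of ring B that carries the lactone oxygen, and 2 and 4 are assumed to be bought as such.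

Step 1
Reactants: 1 cyclopentane-1,3-dione; 2 3-[(tert-butyldimethylsilyl)oxy]propanal
Product: 3 2-{3-[(tert-butyldimethylsilyl)oxy]propyl}cyclopentane-1,3-dione
Conditions: diethyl 2,6-dimethyl-1,4-dihydropyridine-3,5-dicarboxylate (Hantzsch ester, 1.05 equiv), L-proline (10 mol%), CH2Cl2, rt
Reagents that add atoms: none
Why: Knoevenagel condensation of the dione with the aldehyde followed by conjugate hydride transfer from the Hantzsch ester (three-component reductive alkylation) should give clean C2-monoalkylation, which direct alkylation of the dione does not.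

Step 2
Reactants: 3 2-{3-[(tert-butyldimethylsilyl)oxy]propyl}cyclopentane-1,3-dione; 4 2-(chloromethyl)-3,5-dioxahex-1-ene
Product: 5 2-{3-[(tert-butyldimethylsilyl)oxy]propyl}-2-[2-(methoxymethoxy)prop-2-en-1-yl]cyclopentane-1,3-dione
Conditions: K2CO3, NaI (10 mol%), DMF, 60 °C; then xylene, 140 °C
Reagents that add atoms: none
Why: C-alkylation of the 2-alkyl-1,3-dione enolate by the allylic chloride (any O-allylated enol ether is brought to the same product by Claisen rearrangement in the thermal stage) creates the quaternary carbon that becomes C8 and brings in a masked acetonyl arm (C15–C16–C17); no stereocentre is formed yet.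

Step 3
Reactants: 5 2,2-disubstituted cyclopentane-1,3-dione
Product: 6 tert-butyl(3-{1-[2-(methoxymethoxy)prop-2-en-1-yl]-2,5-dimethylidenecyclopentyl}propoxy)dimethylsilane
Conditions: Ph3PCH3Br (4.2 equiv), KN(SiMe3)2 (4.0 equiv), toluene, 0 → 90 °C
Reagents that add atoms: methyltriphenylphosphonium bromide, C[P+](c1ccccc1)(c1ccccc1)c1ccccc1.[Br-]
Why: double Wittig methylenation with the alkoxide-free ylide (no retro-Claisen opening of the dione) turns both ring carbonyls into the methylidene groups that become C11 and C7, keeping the mirror symmetry of ring B.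

Step 4
Reactants: 6 bis-methylidene silyl ether
Product: 7 1-[1-(3-hydroxypropyl)-2,5-dimethylidenecyclopentyl]propan-2-one
Conditions: HCl (0.5 M aq.)/THF 1:4, rt
Reagents that add atoms: water, O
Why: one mild aqueous acid treatment should hydrolyse the methoxymethyl enol ether to the methyl ketone and remove the primary silyl ether, while the 1,1-disubstituted alkenes are not isomerised by dilute acid at room temperature.

Step 5
Reactants: 7 hydroxy ketone
Product: 8 3-[2,5-dimethylidene-1-(2-oxopropyl)cyclopentyl]propanal
Conditions: TEMPO (10 mol%), PhI(OAc)2 (1.1 equiv), CH2Cl2, rt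
Reagents that add atoms: none
Why: nitroxyl-catalysed oxidation of the primary alcohol stops at the aldehyde in anhydrous CH2Cl2 and leaves the ketone and both alkenes untouched.

Step 6
Reactants: 8 keto aldehyde
Product: 10 (2R,3R)-2-methyl-6,9-dimethylidene-2-[(triethylsilyl)oxy]spiro[4.4]nonane-3-carbaldehyde, via hydroxy aldehyde 9 (not isolated)
Conditions: (R)-proline (30 mol%), CH2Cl2, rt; then 2,6-lutidine, Et3SiOTf, –60 °C, same flask
Reagents that add atoms: triethylsilyl trifluoromethanesulfonate, CC[Si](CC)(CC)OS(=O)(=O)C(F)(F)F
Why: the aldehyde forms the E-enamine with (R)-proline and its α-carbon (C13) adds to the tethered methyl ketone in a 5-(enolexo)-exo-trig aldol through the hydrogen-bonded transition state (ketone oxygen toward the carboxylic acid, ring tether anti to the enamine carbon, methyl in the crowded position), which should set C13 and C16 with the hydroxyl trans to the formyl group in the absolute sense opposite to that given by (S)-proline in aldehyde cross-aldol reactions, and silylation in the same flask blocks retro-aldol and dehydration.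

Step 7
Reactants: 10 silyloxy aldehyde
Product: 11 tricyclic homoallylic alcohol (rings B, C and D; C9=C10; 6-methylidene; 12-OH; 16-OSiEt3)
Conditions: Me2AlCl (1.5 equiv), CH2Cl2, –78 → –20 °C
Reagents that add atoms: none
Why: Me2AlCl coordinates the aldehyde oxygen and the electron-rich 1,1-disubstituted alkene C9=C11 attacks C12 through its terminal carbon C11 while an allylic hydrogen of C10 passes to oxygen (concerted or closely asynchronous carbonyl-ene reaction). The closest known reaction type is the Lewis-acid-promoted intramolecular carbonyl-ene cyclisation of alkenyl aldehydes with the tether on the central carbon of the ene unit (type 2 in the usual classification), as shown by methylidenecycloalkanes with aldehydes under Me2AlCl. Ring C closes as a six-membered chair, exo with respect to the carbonyl group, the ene double bond moving out of the new ring to C9=C10, and this completes the bicyclo[3.2.1]octane. C8 becomes a stereocentre by group selection: the formyl group on C13 can reach only the methylidene on its own face of ring D, so the C13 centre set in step 6 fixes C8, while the C12 carbinol centre is uncontrolled and is removed in steps 8 and 9. The step needs group selectivity between the two methylidene groups (secured by the 1,3-cis geometry across ring D), regioselective hydrogen transfer (only C10 carries allylic hydrogens, C8 being quaternary) and chemoselectivity (the silyl ether prevents retro-aldol and no other carbonyl group is present).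

Step 8
Reactants: 11 tricyclic homoallylic alcohol
Product: 12 C12 O-(imidazol-1-ylcarbonothioyl) derivative of 11
Conditions: 1,1'-thiocarbonyldiimidazole (1.5 equiv), DMAP (10 mol%), ClCH2CH2Cl, 60 °C
Reagents that add atoms: 1,1'-thiocarbonyldiimidazole, S=C(n1ccnc1)n1ccnc1
Why: the secondary C12 hydroxyl is thioacylated as the first half of a Barton–McCombie deoxygenation; the tertiary oxygen is already silylated.

Step 9
Reactants: 12 thiocarbonyl imidazolide
Product: 13 tricyclic diene (C9=C10 and C6=C7; 16-OSiEt3)
Conditions: Bu3SnH (3 equiv, 0.3 M), AIBN (10 mol%), toluene, 100 °C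
Reagents that add atoms: none
Why: Barton–McCombie radical deoxygenation removes the helper oxygen at C12, and the high stannane concentration lets hydrogen transfer to the secondary C12 radical outrun the reversible 3-exo attack on C9=C10.

Step 10
Reactants: 13 tricyclic diene
Product: 14 C10,C7-diol (mixture at C6, C9 and C10)
Conditions: BH3·THF (3 equiv), THF, 0 °C → rt; then NaOH (3 M aq.), H2O2 (30%), 0 °C → rt
Reagents that add atoms: hydrogen peroxide, OO
Why: hydroboration–oxidation places oxygen on the less substituted carbon of each alkene (C10 and C7); the new centres at C6 and C10 are erased and C9 is equilibrated in later steps, so no facial control is needed.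

Step 11
Reactants: 14 diol
Product: 15 10-oxo-7-oic acid (mixture at C6 and C9)
Conditions: RuCl3·xH2O (5 mol%), NaIO4 (4 equiv), NaHCO3, CCl4/MeCN/H2O, 0 °C → rt
Reagents that add atoms: water, O
Why: catalytic ruthenium tetroxide oxidises the secondary alcohol to the C10 ketone and the primary alcohol to the C7 acid in one operation, and the substrate has no alkene or arene left to be attacked.

Step 12
Reactants: 15 keto acid
Product: 16 benzyl ester of the 10-ketone (B/C cis, 9β-H; mixture at C6)
Conditions: BnBr, K2CO3, DMF, rt; then DBU (0.2 equiv), 50 °C, same pot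
Reagents that add atoms: benzyl bromide, BrCc1ccccc1
Why: carboxylate O-alkylation gives an ester removable without base at the end, and DBU should equilibrate C9 (α to the ketone) to the cis B/C fusion, the more stable arrangement for a cyclopentanone fused next to a quaternary ring-fusion carbon (as with 15-oxo steroids).

Step 13
Reactants: 16 keto benzyl ester
Product: 19 enone ester (C5=C6 conjugated to the C10 ketone and the C7 ester), via C5 selenide 17 (not isolated), via selenoxide 18 (not isolated)
Conditions: LiN(i-Pr)2 (1.1 equiv), THF, –78 °C; PhSeBr; then H2O2 (30%), pyridine, CH2Cl2, 0 °C → rt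
Reagents that add atoms: none
Why: kinetic enolisation takes the C5 methylene and not the hindered C9 methine, and selenoxide syn-elimination can only run toward C6–H, so the C5=C6 enoate should form regioselectively.

Step 14
Reactants: 19 enone ester; 20 2-(2-bromoethyl)-1,3-dioxolane; 21 propanoyl chloride
Product: 23 C10 propanoate carrying the 2-(1,3-dioxolan-2-yl)ethyl chain, via tertiary alkoxide 22 (not isolated)
Conditions: 20, Mg, THF, 25 °C; CeCl3 (anhydrous, 1.5 equiv), THF, –78 °C; 19; then 21, –78 → 0 °C
Reagents that add atoms: none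
Why: the organocerium reagent adds 1,2 to the C10 ketone (no conjugate addition, no enolisation, ester untouched) from the β face because C11 on C9 screens the α face, which places O10 α and C1 β, and the metal alkoxide is acylated in the flask.

Step 15
Reactants: 23 C10 propanoate
Product: 24 19,10-lactone (C4-H epimers; 5β-H; C7 ester β)
Conditions: KOt-Bu (0.2 equiv), THF/t-BuOH 10:1, –20 → 0 °C
Reagents that add atoms: none
Why: the propanoate enolate adds 5-exo-trig to C5 of the enoate (intramolecular Michael addition), the O10 tether forcing attack on the α face and so a cis-fused γ-lactone, and the C6 ester then equilibrates under the same base to the position trans to C4.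

Step 16
Reactants: 24 lactone acetal
Product: 25 lactone aldehyde (C3 formyl; free 16-OH)
Conditions: HCl (1 M aq.), THF, rt
Reagents that add atoms: water, O
Why: aqueous acid hydrolyses the dioxolane to the C3 aldehyde and removes the tertiary triethylsilyl ether without touching the lactone or the benzyl ester.

Step 17
Reactants: 25 lactone aldehyde
Product: 26 ring-A aldol product (3-hydroxy, both C3 epimers)
Conditions: KOt-Bu (0.3 equiv), t-BuOH/THF, 0 °C
Reagents that add atoms: none
Why: under reversible base the lactone enolate at C4 adds to the C3 aldehyde in a 6-(enolexo)-exo-trig aldol that closes ring A, the bridged lactone allowing only one configuration at the new quaternary C4, while the C3 configuration need not be controlled here.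

Step 18
Reactants: 26 aldol product
Product: 27 3-oxo lactone benzyl ester
Conditions: Dess–Martin periodinane (1.5 equiv), NaHCO3, CH2Cl2, rt
Reagents that add atoms: none
Why: the secondary C3 alcohol is oxidised under neutral conditions (the tertiary 16-OH is inert) so that both aldol epimers converge on one ketone.

Step 19
Reactants: 27 3-ketone
Product: 28 benzyl ester of the target gibberellin (3β-OH)
Conditions: K[(s-Bu)3BH] (K-Selectride, 2.2 equiv), THF, –78 °C
Reagents that add atoms: none
Why: the bulky hydride should approach C3 along the equatorial trajectory, because the axial (β) approach is screened by the axial hydrogens on C1 and C5, and so give the axial 3β-alcohol without reducing the lactone or ester.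

Step 20
Reactants: 28 benzyl ester of the target gibberellin
Product: 29 target gibberellin (free 7-acid)
Conditions: H2 (1 atm), 10% Pd/C, EtOAc, rt
Reagents that add atoms: none
Why: hydrogenolysis frees the C7 acid under neutral conditions, which avoids the base-induced retro-aldol epimerisation at C3; the target has no alkene that could be reduced.

**Compound list**

1 | cyclopentane-1,3-dione | O=C1CCC(=O)C1 | starting material
2 | 3-[(tert-butyldimethylsilyl)oxy]propanal | O=CCCO[Si](C)(C)C(C)(C)C | starting material
3 | 2-{3-[(tert-butyldimethylsilyl)oxy]propyl}cyclopentane-1,3-dione | O=C1CCC(=O)C1CCCO[Si](C)(C)C(C)(C)C | intermediate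
4 | 2-(chloromethyl)-3,5-dioxahex-1-ene [3-chloro-2-(methoxymethoxy)prop-1-ene] | C=C(CCl)OCOC | starting material
5 | 2-{3-[(tert-butyldimethylsilyl)oxy]propyl}-2-[2-(methoxymethoxy)prop-2-en-1-yl]cyclopentane-1,3-dione | O=C1CCC(=O)C1(CCCO[Si](C)(C)C(C)(C)C)CC(=C)OCOC | intermediate
6 | tert-butyl(3-{1-[2-(methoxymethoxy)prop-2-en-1-yl]-2,5-dimethylidenecyclopentyl}propoxy)dimethylsilane | C=C1CCC(=C)C1(CCCO[Si](C)(C)C(C)(C)C)CC(=C)OCOC | intermediate
7 | 1-[1-(3-hydroxypropyl)-2,5-dimethylidenecyclopentyl]propan-2-one | C=C1CCC(=C)C1(CCCO)CC(C)=O | intermediate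
8 | 3-[2,5-dimethylidene-1-(2-oxopropyl)cyclopentyl]propanal | C=C1CCC(=C)C1(CCC=O)CC(C)=O | intermediate
9 | (2R,3R)-2-hydroxy-2-methyl-6,9-dimethylidenespiro[4.4]nonane-3-carbaldehyde (OH trans to CHO) | O=C[C@@H]1CC2(C[C@@]1(C)O)C(=C)CCC2=C | intermediate
10 | (2R,3R)-2-methyl-6,9-dimethylidene-2-[(triethylsilyl)oxy]spiro[4.4]nonane-3-carbaldehyde | O=C[C@@H]1CC2(C[C@@]1(C)O[Si](CC)(CC)CC)C(=C)CCC2=C | intermediate
11 | B/C/D tricycle: bicyclo[3.2.1]octane (C8, C9, C11–C16) fused at C8–C9 to cyclopentene ring B (C9=C10, 6-methylidene); 12-OH (either epimer); 16-methyl endo, 16-OSiEt3 exo; C8, C13, C16 as in the target | C1=C2CC(O)[C@@H]3C[C@]2(C[C@@]3(C)O[Si](CC)(CC)CC)C(=C)C1 | intermediate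
12 | 12-O-(imidazol-1-ylcarbonothioyl) derivative of 11 | C1=C2CC(OC(=S)n4ccnc4)[C@@H]3C[C@]2(C[C@@]3(C)O[Si](CC)(CC)CC)C(=C)C1 | intermediate
13 | 12-deoxy tricyclic diene (C9=C10, 6-methylidene, 16-OSiEt3 exo) | C1=C2CC[C@@H]3C[C@]2(C[C@@]3(C)O[Si](CC)(CC)CC)C(=C)C1 | intermediate
14 | 10-hydroxy-6-(hydroxymethyl) tricycle (mixture at C6, C9, C10; 16-OSiEt3) | OC1C2CC[C@@H]3C[C@]2(C[C@@]3(C)O[Si](CC)(CC)CC)C(CO)C1 | intermediate
15 | 10-oxo tricyclic 7-carboxylic acid (mixture at C6, C9; 16-OSiEt3) | O=C1C2CC[C@@H]3C[C@]2(C[C@@]3(C)O[Si](CC)(CC)CC)C(C(=O)O)C1 | intermediate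
16 | benzyl ester of 15 with 9β-H (B/C cis); mixture at C6 | O=C1[C@@H]2CC[C@@H]3C[C@]2(C[C@@]3(C)O[Si](CC)(CC)CC)C(C(=O)OCc4ccccc4)C1 | intermediate
17 | 5-(phenylselanyl) derivative of 16 | O=C1[C@@H]2CC[C@@H]3C[C@]2(C[C@@]3(C)O[Si](CC)(CC)CC)C(C(=O)OCc4ccccc4)C1[Se]c1ccccc1 | intermediate
18 | selenoxide of 17 | O=C1[C@@H]2CC[C@@H]3C[C@]2(C[C@@]3(C)O[Si](CC)(CC)CC)C(C(=O)OCc4ccccc4)C1[Se](=O)c1ccccc1 | intermediate
19 | benzyl 10-oxo tricyclic 5-ene-7-oate (C5=C6; 9β-H; 16-OSiEt3) | O=C1[C@@H]2CC[C@@H]3C[C@]2(C[C@@]3(C)O[Si](CC)(CC)CC)C(C(=O)OCc4ccccc4)=C1 | intermediate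
20 | 2-(2-bromoethyl)-1,3-dioxolane | BrCCC1OCCO1 | starting material
21 | propanoyl chloride | CCC(Cl)=O | starting material
22 | C10 tertiary carbinol present as its metal alkoxide (10α-O, 10β-[2-(1,3-dioxolan-2-yl)ethyl]; drawn as the alcohol) | O[C@]3(CCC1OCCO1)[C@@H]1CC[C@@H]4C[C@]1(C[C@@]4(C)O[Si](CC)(CC)CC)C(C(=O)OCc2ccccc2)=C3 | intermediate
23 | C10 propanoate of 22 | CCC(=O)O[C@]3(CCC1OCCO1)[C@@H]1CC[C@@H]4C[C@]1(C[C@@]4(C)O[Si](CC)(CC)CC)C(C(=O)OCc2ccccc2)=C3 | intermediate
24 | 19,10-γ-lactone (cis-fused; 5β-H; 6β-CO2Bn; C4-H, both C4 epimers; C1–C3 chain as dioxolane; 16-OSiEt3) | CC2C(=O)O[C@]3(CCC1OCCO1)[C@@H]1CC[C@@H]4C[C@]1(C[C@@]4(C)O[Si](CC)(CC)CC)[C@@H](C(=O)OCc5ccccc5)[C@@H]32 | intermediate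
25 | lactone aldehyde (C3 formyl; free 16-OH exo) | CC2C(=O)O[C@]3(CCC=O)[C@@H]1CC[C@@H]4C[C@]1(C[C@@]4(C)O)[C@@H](C(=O)OCc5ccccc5)[C@@H]32 | intermediate
26 | ring-A aldol product: 3-hydroxy 19,10-lactone benzyl ester, i.e. 28 as a mixture of C3 epimers | C[C@@]12C(=O)O[C@]3(CCC1O)[C@@H]1CC[C@@H]4C[C@]1(C[C@@]4(C)O)[C@@H](C(=O)OCc5ccccc5)[C@@H]32 | intermediate
27 | 3-oxo lactone benzyl ester (3-dehydro derivative of 28) | C[C@@]12C(=O)O[C@]3(CCC1=O)[C@@H]1CC[C@@H]4C[C@]1(C[C@@]4(C)O)[C@@H](C(=O)OCc5ccccc5)[C@@H]32 | intermediate
28 | benzyl ester of the target gibberellin (7-benzyl ester; 3β-OH; 16-OH exo) | C[C@@]12C(=O)O[C@]3(CC[C@@H]1O)[C@@H]1CC[C@@H]4C[C@]1(C[C@@]4(C)O)[C@@H](C(=O)OCc5ccccc5)[C@@H]32 | intermediate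
29 | target gibberellin: (3S,4S,5R,6S,8R,9R,10R,13R,16R)-3,16-dihydroxy-20-norgibberellane-7,19-dioic acid 19,10-lactone (3β-OH; 16-OH exo, 16-methyl endo) | C[C@@]12C(=O)O[C@]3(CC[C@@H]1O)[C@@H]1CC[C@@H]4C[C@]1(C[C@@]4(C)O)[C@@H](C(=O)O)[C@@H]32 | target

**Totals and risks**

Total step count: 20. Longest linear sequence: 20 steps (from 1).

The three steps most likely to fail:

Step 6. What may go wrong: loss of water from the tertiary aldol through the enamine and iminium forms, or weak facial discrimination when a ketone is the acceptor.

Step 14. What may go wrong: sluggish O-acylation of the hindered tertiary alkoxide, or ionisation and elimination of the tertiary allylic ester. The fallback closes the lactone by acyl substitution instead of Michael addition and sets out from 16. The kinetic enolate (LiN(i-Pr)2, –78 °C) is alkylated at C5 with methyl 2-bromopropanoate to the keto diester F1, and DBU sets C5 and C6 trans (propanoate α, benzyl ester β). The organocerium reagent made from 20 and CeCl3 then adds to C10 from the β face, and the resulting alkoxide should close onto the methyl ester on warming, with loss of methanol. This returns the route to 24 and bypasses steps 13 to 15.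

Step 19. What may go wrong: hydride delivery along the axial trajectory, which would give the equatorial 3α-alcohol. The fallback uses equilibration and recycling instead of reduction and sets out from 26. The aldol mixture of step 17 is separated; its 3β epimer is 28. The 3α-epimer F2 is returned to the catalytic KOt-Bu conditions of step 17, where retro-aldol and aldol re-equilibrate C3, and is recycled until the material has come back to the route at 28.

Further compounds
F1 | step 14 | C5-(1-methoxy-1-oxopropan-2-yl) derivative of ketone 16 (keto diester) | COC(=O)C(C)C1C(=O)[C@@H]2CC[C@@H]3C[C@]2(C[C@@]3(C)O[Si](CC)(CC)CC)C1C(=O)OCc1ccccc1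
F2 | step 19 | 3α-epimer of benzyl ester 28 | C[C@@]12C(=O)O[C@]3(CC[C@H]1O)[C@@H]1CC[C@@H]4C[C@]1(C[C@@]4(C)O)[C@@H](C(=O)OCc5ccccc5)[C@@H]32
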